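Ring labels used below: ring A = 4-oxyphenyl on C2, ring B = benzo ring, ring C = dihydrofuran, ring D = 3,5-dioxyphenyl on C3, ring E = 3,5-dioxyphenyl of the styryl arm; in the stilbene, C7 sits on ring A and C8 on ring D.

Retrosynthesis: first the five O–Si bonds, then the aryl–vinyl bond C5–Cα of the styryl arm (Mizoroki–Heck on a 5-triflate), then both ring-forming bonds of ring C, C3–C3a and O1–C2, in one formal [3+2] step back to 1,4-benzoquinone and silylated resveratrol.
Forward: resveratrol is silylated; its alkene is joined to benzoquinone, which builds ring C onto what becomes ring B and leaves a 5-OH; triflation, Heck coupling with a separately made 3,5-disilyloxystyrene (ring E) and global desilylation finish a convergent route.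
Enabling feature: in the phenol series, C8 of the 4-oxystilbene and the ring B carbon ortho to oxygen (C3a) are both nucleophilic. At the quinone oxidation level C3a is an enone β-carbon and accepts C8, while C7, made cationic and stabilised by the para oxygen of ring A, is caught by the adjacent quinone oxygen (O1).
Stereochemistry: C3 comes from a chiral cationic oxazaborolidine that decides which alkene face bonds to the quinone; C2 follows from C3 (same-face addition to the E-alkene gives trans, which is also the thermodynamic arrangement); the E-alkene of the arm comes from syn β-hydride elimination in the Heck step.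
Helper: the second quinone oxygen ends as the 5-OH, is turned into a triflate and leaves in the Heck step.

Key step: step 2

Assumption: the sense of induction of the chiral Lewis acid in step 2 cannot be predicted with certainty; the catalyst enantiomer is chosen to deliver the (2S,3S) product once a first run shows the sense.

Step 1
Reactants: 1 trans-resveratrol
Product: 2 (E)-1-[3,5-bis(triisopropylsilyloxy)phenyl]-2-[4-(triisopropylsilyloxy)phenyl]ethene
Conditions: TIPSCl (3.6 equiv), imidazole (7 equiv), DMF, rt
Reagents that add atoms: triisopropylsilyl chloride (TIPSCl), CC(C)[Si](Cl)(C(C)C)C(C)C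
Why: Silyl ether formation on all three phenols is routine, keeps the para oxygen of ring A as a donor for the alkene, shields the free positions of ring D and gives groups that fall off together at the end; no stereocentre is made and the E-alkene is untouched.

Step 2
Reactants: 2 (E)-1-[3,5-bis(triisopropylsilyloxy)phenyl]-2-[4-(triisopropylsilyloxy)phenyl]ethene (1.2 equiv); 3 1,4-benzoquinone (1.0 equiv)
Product: 5 (2S,3S)-3-[3,5-bis(triisopropylsilyloxy)phenyl]-2-[4-(triisopropylsilyloxy)phenyl]-2,3-dihydro-1-benzofuran-5-ol, via open-chain benzylic cation 4 (not isolated)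
Conditions: 1-(2-methylphenyl)-3,3-diphenyltetrahydro-1H,3H-pyrrolo[1,2-c][1,3,2]oxazaborole (20 mol %, whichever enantiomer gives 5), HN(SO2CF3)2 (20 mol %), 4 Å MS, CH2Cl2, −78 → −20 °C
Reagents that add atoms: none
Why: Proposed new method: the cationic boron Lewis acid binds one carbonyl oxygen of 3 and activates the adjoining C=C as a Michael acceptor, C8 of 2 attacks its β-carbon, which becomes C3a, and the 4-silyloxybenzylic cation 4 left at C7 is trapped by the neighbouring quinone oxygen, which becomes O1, while the six-membered ring aromatises to the phenol. The closest known reaction type is the chiral-Lewis-acid-catalysed formal [3+2] cycloaddition of 1,4-benzoquinones with enol ethers and of 2-alkoxy-1,4-benzoquinones with (E)-propenylarenes to 2,3-dihydrobenzofuran-5-ols; parent benzoquinone with a 1,2-diarylethene under an enantioselective catalyst goes beyond it. Ring C is closed by two bonds, C3–C3a in the intermolecular conjugate addition and O1–C2 in a 5-exo-trig attack of oxygen on the benzylic cation. C3 is set under catalyst control, since the bound catalyst shields one face of the enone and an endo-type approach with ring A over the quinone decides which alkene face reacts, and C2 is set by C3 because carbon and oxygen add to the same face of the E-alkene, which places rings A and D trans, the arrangement also favoured thermodynamically should the benzylic C2–O bond ionise reversibly. The step needs regioselectivity (C8 and not C7 must bond to the quinone), secured by the para silyloxy group of ring A that stabilises positive charge only at C7, chemoselectivity for the alkene over the oxygenated rings A and D, secured by the bulky TIPS ethers next to their free positions, and facial selectivity, which rests on the catalyst.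

Step 3
Reactants: 5 (2S,3S)-3-[3,5-bis(triisopropylsilyloxy)phenyl]-2-[4-(triisopropylsilyloxy)phenyl]-2,3-dihydro-1-benzofuran-5-ol
Product: 6 (2S,3S)-3-[3,5-bis(triisopropylsilyloxy)phenyl]-2-[4-(triisopropylsilyloxy)phenyl]-2,3-dihydro-1-benzofuran-5-yl trifluoromethanesulfonate
Conditions: PhNTf2, Et3N, DMAP (cat.), CH2Cl2, 0 °C → rt
Reagents that add atoms: N-phenylbis(trifluoromethanesulfonimide) (PhNTf2), O=S(=O)(N(c1ccccc1)S(=O)(=O)C(F)(F)F)C(F)(F)F
Why: Sulfonylation of the only free phenol to the aryl triflate is routine and mild enough to leave the aryl silyl ethers and both benzylic stereocentres untouched.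

Step 4
Reactants: 7 3,5-dihydroxybenzaldehyde
Product: 8 3,5-bis(triisopropylsilyloxy)benzaldehyde
Conditions: TIPSCl (2.4 equiv), imidazole (5 equiv), DMF, rt
Reagents that add atoms: triisopropylsilyl chloride (TIPSCl), CC(C)[Si](Cl)(C(C)C)C(C)C
Why: Silyl ether formation on both phenols is routine and the aldehyde is inert to TIPSCl and imidazole.

Step 5
Reactants: 8 3,5-bis(triisopropylsilyloxy)benzaldehyde
Product: 9 3,5-bis(triisopropylsilyloxy)styrene
Conditions: Ph3PCH3Br, n-BuLi, THF, 0 °C; then 8, 0 °C → rt
Reagents that add atoms: methyltriphenylphosphonium bromide, C[P+](c1ccccc1)(c1ccccc1)c1ccccc1.[Br-]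
Why: Wittig methylenation of an aromatic aldehyde with the non-stabilised ylide made in the flask is reliable, the aryl silyl ethers tolerate the salt-free ylide at low temperature, and a terminal alkene raises no stereochemical question.

Step 6
Reactants: 6 (2S,3S)-3-[3,5-bis(triisopropylsilyloxy)phenyl]-2-[4-(triisopropylsilyloxy)phenyl]-2,3-dihydro-1-benzofuran-5-yl trifluoromethanesulfonate; 9 3,5-bis(triisopropylsilyloxy)styrene
Product: 10 (2S,3S)-5-{(E)-2-[3,5-bis(triisopropylsilyloxy)phenyl]ethenyl}-3-[3,5-bis(triisopropylsilyloxy)phenyl]-2-[4-(triisopropylsilyloxy)phenyl]-2,3-dihydro-1-benzofuran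
Conditions: PdCl2(PPh3)2 (5 mol %), LiCl, Et3N, DMF, 100 °C, argon
Reagents that add atoms: none
Why: In this Mizoroki–Heck reaction zerovalent palladium formed in the flask inserts into the aryl triflate, chloride keeps the neutral pathway so that the aryl group adds to the terminal alkene carbon, syn β-hydride elimination gives the E-alkene, and C2 and C3 are not acidic enough to epimerise with Et3N.

Step 7
Reactants: 10 (2S,3S)-5-{(E)-2-[3,5-bis(triisopropylsilyloxy)phenyl]ethenyl}-3-[3,5-bis(triisopropylsilyloxy)phenyl]-2-[4-(triisopropylsilyloxy)phenyl]-2,3-dihydro-1-benzofuran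
Product: 11 (2S,3S)-trans-δ-viniferin
Conditions: Bu4NF (TBAF, 6 equiv), AcOH (6 equiv), THF, 0 °C, argon, dark
Reagents that add atoms: none
Why: Fluoride-mediated desilylation cleaves all five aryl silyl ethers through Si–F bond formation, and the acetic acid buffer keeps the phenols protonated, so that opening of ring C through a quinone methide of ring A, air oxidation and alkene isomerisation should be avoided and both stereocentres are kept.

Compound list
1 | trans-resveratrol, (E)-5-[2-(4-hydroxyphenyl)ethenyl]benzene-1,3-diol | Oc1ccc(/C=C/c2cc(O)cc(O)c2)cc1 | starting material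
2 | (E)-1-[3,5-bis(triisopropylsilyloxy)phenyl]-2-[4-(triisopropylsilyloxy)phenyl]ethene | CC(C)[Si](Oc1ccc(/C=C/c2cc(O[Si](C(C)C)(C(C)C)C(C)C)cc(O[Si](C(C)C)(C(C)C)C(C)C)c2)cc1)(C(C)C)C(C)C | intermediate
3 | 1,4-benzoquinone | O=C1C=CC(=O)C=C1 | starting material
4 | open-chain benzylic cation, (2S)-2-[3,5-bis(triisopropylsilyloxy)phenyl]-2-(2,5-dihydroxyphenyl)-1-[4-(triisopropylsilyloxy)phenyl]ethan-1-ylium, drawn without the bound catalyst (not isolated) | CC(C)[Si](Oc1ccc([CH+][C@H](c2cc(O)ccc2O)c2cc(O[Si](C(C)C)(C(C)C)C(C)C)cc(O[Si](C(C)C)(C(C)C)C(C)C)c2)cc1)(C(C)C)C(C)C | intermediate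
5 | (2S,3S)-3-[3,5-bis(triisopropylsilyloxy)phenyl]-2-[4-(triisopropylsilyloxy)phenyl]-2,3-dihydro-1-benzofuran-5-ol (trans) | CC(C)[Si](Oc1ccc([C@H]2Oc3ccc(O)cc3[C@@H]2c2cc(O[Si](C(C)C)(C(C)C)C(C)C)cc(O[Si](C(C)C)(C(C)C)C(C)C)c2)cc1)(C(C)C)C(C)C | intermediate
6 | (2S,3S)-3-[3,5-bis(triisopropylsilyloxy)phenyl]-2-[4-(triisopropylsilyloxy)phenyl]-2,3-dihydro-1-benzofuran-5-yl trifluoromethanesulfonate | CC(C)[Si](Oc1ccc([C@H]2Oc3ccc(OS(=O)(=O)C(F)(F)F)cc3[C@@H]2c2cc(O[Si](C(C)C)(C(C)C)C(C)C)cc(O[Si](C(C)C)(C(C)C)C(C)C)c2)cc1)(C(C)C)C(C)C | intermediate
7 | 3,5-dihydroxybenzaldehyde | O=Cc1cc(O)cc(O)c1 | starting material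
8 | 3,5-bis(triisopropylsilyloxy)benzaldehyde | O=Cc1cc(O[Si](C(C)C)(C(C)C)C(C)C)cc(O[Si](C(C)C)(C(C)C)C(C)C)c1 | intermediate
9 | 3,5-bis(triisopropylsilyloxy)styrene | C=Cc1cc(O[Si](C(C)C)(C(C)C)C(C)C)cc(O[Si](C(C)C)(C(C)C)C(C)C)c1 | intermediate
10 | (2S,3S)-5-{(E)-2-[3,5-bis(triisopropylsilyloxy)phenyl]ethenyl}-3-[3,5-bis(triisopropylsilyloxy)phenyl]-2-[4-(triisopropylsilyloxy)phenyl]-2,3-dihydro-1-benzofuran | CC(C)[Si](Oc1ccc([C@H]2Oc3ccc(/C=C/c4cc(O[Si](C(C)C)(C(C)C)C(C)C)cc(O[Si](C(C)C)(C(C)C)C(C)C)c4)cc3[C@@H]2c2cc(O[Si](C(C)C)(C(C)C)C(C)C)cc(O[Si](C(C)C)(C(C)C)C(C)C)c2)cc1)(C(C)C)C(C)C | intermediate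
11 | (2S,3S)-trans-δ-viniferin | Oc1ccc([C@H]2Oc3ccc(/C=C/c4cc(O)cc(O)c4)cc3[C@@H]2c2cc(O)cc(O)c2)cc1 | target

Total step count: 7
Longest linear sequence: 5 steps (steps 1, 2, 3, 6, 7)

Steps most likely to fail

The riskiest is step 2, the one step that goes beyond known chemistry. Facial discrimination may be poor because parent benzoquinone offers the catalyst no second binding point. Electron transfer from the stilbene to the activated quinone may divert material into radical-cation dimerisation. Ring D may compete as a Friedel–Crafts nucleophile, or the reaction may stall at a cyclobutane stage. The fallback uses known chemistry and sets out from 1. Oxidative dimerisation of unprotected resveratrol with AgOAc in MeOH at 50 °C proceeds by phenoxyl radical coupling of C8 of one unit with the ring carbon ortho to the hydroxyl of the other, followed by 5-exo-trig closure of the phenol onto the quinone methide. It should give the racemic trans dimer, that is 11 together with its mirror image (2R,3R)-trans-δ-viniferin F1. Preparative HPLC on a cellulose tris(3,5-dimethylphenylcarbamate) phase should then separate the two. The fallback comes back to the route at 11, so steps 3 to 7 are not needed; it gives up half of the material.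

Next is step 6. Insertion of palladium into the electron-rich aryl triflate may be slow, so that cleavage of the triflate S–O bond by the base, partial loss of silyl groups at 100 °C, or arylation at the internal alkene carbon through a cationic pathway may compete. The fallback sets out from 8 and 6. Boron-Wittig olefination of 8 with CH2(Bpin)2 and lithium 2,2,6,6-tetramethylpiperidide (THF, −78 °C → rt) should give (E)-2-[3,5-bis(triisopropylsilyloxy)phenyl]ethenylboronic acid pinacol ester F2. Suzuki–Miyaura coupling of F2 with triflate 6 (Pd(PPh3)4, K3PO4, dioxane/H2O, 80 °C) then fixes both the position and the geometry of the alkene in the boron partner. The fallback comes back to the route at 10.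

Third is step 7. Release of five phenoxides at once may lead to base-induced opening of ring C through the quinone methide of ring A, to oxidation by air, or to light-induced E to Z isomerisation during isolation. The fallback sets out from 10. Fluoride cleavage in the presence of acetic anhydride (TBAF, Ac2O, THF, 0 °C) should trap each phenoxide as it forms and give (2S,3S)-trans-δ-viniferin pentaacetate F3, a stable derivative that can be purified. Transesterification with catalytic K2CO3 in degassed MeOH at 0 °C should then release the phenols under mild conditions. The fallback comes back to the route at 11.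

Further compounds
F1 | step 2 | (2R,3R)-trans-δ-viniferin | Oc1ccc([C@@H]2Oc3ccc(/C=C/c4cc(O)cc(O)c4)cc3[C@H]2c2cc(O)cc(O)c2)cc1
F2 | step 6 | (E)-2-[3,5-bis(triisopropylsilyloxy)phenyl]ethenylboronic acid pinacol ester | CC(C)[Si](Oc1cc(/C=C/B2OC(C)(C)C(C)(C)O2)cc(O[Si](C(C)C)(C(C)C)C(C)C)c1)(C(C)C)C(C)C
F3 | step 7 | (2S,3S)-trans-δ-viniferin pentaacetate | CC(=O)Oc1ccc([C@H]2Oc3ccc(/C=C/c4cc(OC(C)=O)cc(OC(C)=O)c4)cc3[C@@H]2c2cc(OC(C)=O)cc(OC(C)=O)c2)cc1
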